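**Retrosynthetic overview**
1. Target 13 ⇒ aryl chloride 10 + alkenyl boronate 11 (Suzuki coupling, then acetal hydrolysis); the free phenol comes from an aryl bromide (hydroxylation) and the CH2OH from a vinyl group (ozonolysis, reduction).
2. The dioxane ring is the only ring built (both benzene rings are bought); it is closed in step 3 by intramolecular aryl C–O coupling of the syn alcohol 6, with retention at both carbons.
3. Key C–C bond (between the two sp3 carbons of the dioxane) ⇐ 3,4,5-trimethoxybenzaldehyde 5 + aryloxyallene 4. The oxygen-bearing allene carbon, normally an acceptor, is turned into a donor (α-aryloxyallyl-ruthenium) and sets both stereocentres at once.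
4. 4 ⇐ 2,6-dibromo-4-chlorophenol 1 + propargyl bromide 2; the three halogens of 1 later become the ring oxygen, the free OH and the enal.

The enantiomer of BINAP in step 2 is chosen so that (1S,2S)-6 is formed, and the facial sense is checked on the first run (chiral HPLC or Mosher ester of 6).

**Step 1**
Reactants: 1 2,6-dibromo-4-chlorophenol; 2 propargyl bromide (3-bromoprop-1-yne)
Product: 4 1,3-dibromo-5-chloro-2-(propa-1,2-dien-1-yloxy)benzene, via aryl propargyl ether 3 (not isolated)
Conditions: K2CO3, acetone, 56 °C; filter, concentrate; then KOtBu (0.3 equiv), THF, 0 °C to rt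
Reagents that add atoms: none
Why: Williamson O-alkylation (SN2) of the acidic phenol, then base-catalysed propargyl-to-allenyl prototropic isomerisation, which stops at the aryloxyallene with substoichiometric KOtBu at low temperature; no stereocentre is formed.

**Step 2**
Reactants: 4 1,3-dibromo-5-chloro-2-(propa-1,2-dien-1-yloxy)benzene; 5 3,4,5-trimethoxybenzaldehyde
Product: 6 (1S,2S)-2-(2,6-dibromo-4-chlorophenoxy)-1-(3,4,5-trimethoxyphenyl)but-3-en-1-ol (syn)
Conditions: RuH2(CO)(PPh3)3 (5 mol %), BINAP (6 mol %, the enantiomer that delivers the drawn configuration), 2-propanol (3 equiv), THF, 75 °C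
Reagents that add atoms: none
Why: Proposed new method: a ruthenium hydride fed by 2-propanol hydrometalates the terminal C=C of 4 anti to the bulky aryloxy group to give a (Z)-γ-aryloxy-σ-allylruthenium, whose oxygen-bearing carbon (an α-aryloxy carbanion equivalent, the reverse of its normal acceptor character) adds to the aldehyde carbon through a closed chair SE2′ transition state, so the Z geometry gives the syn pair and BINAP selects the aldehyde face to give (1S,2S); the closest known reaction type is the Krische-type transfer-hydrogenative carbonyl allylation with alkoxyallenes and allenamides, which gives branched α-heteroatom-substituted homoallylic alcohols.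

**Step 3**
Reactants: 6 (1S,2S)-2-(2,6-dibromo-4-chlorophenoxy)-1-(3,4,5-trimethoxyphenyl)but-3-en-1-ol
Product: 7 (2S,3S)-5-bromo-7-chloro-3-ethenyl-2-(3,4,5-trimethoxyphenyl)-2,3-dihydro-1,4-benzodioxine (trans)
Conditions: CuI (10 mol %), 3,4,7,8-tetramethyl-1,10-phenanthroline (20 mol %), Cs2CO3 (2 equiv), toluene, 100 °C
Reagents that add atoms: none
Why: Intramolecular Ullmann-type C–O coupling of the secondary alkoxide with either of the two equivalent ortho bromides closes the six-membered ring; no bond at either stereocentre is broken, so syn-6 gives the trans ring with both centres retained, and the aryl chloride is inert to copper at this temperature.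

**Step 4**
Reactants: 7 (2S,3S)-5-bromo-7-chloro-3-ethenyl-2-(3,4,5-trimethoxyphenyl)-2,3-dihydro-1,4-benzodioxine
Product: 9 [(2S,3S)-8-bromo-6-chloro-3-(3,4,5-trimethoxyphenyl)-2,3-dihydro-1,4-benzodioxin-2-yl]methanol, via aldehyde 8 (not isolated)
Conditions: O3, CH2Cl2, −78 °C; PPh3, −78 to 0 °C; then NaBH4, MeOH, 0 °C
Reagents that add atoms: ozone, [O-][O+]=O
Why: Ozonolysis of the terminal alkene (far more reactive than the arenes when ozone is titrated) with reductive work-up, then immediate cold borohydride reduction of the α-aryloxy aldehyde before it can epimerise, so both stereocentres are kept.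

**Step 5**
Reactants: 9 [(2S,3S)-8-bromo-6-chloro-3-(3,4,5-trimethoxyphenyl)-2,3-dihydro-1,4-benzodioxin-2-yl]methanol
Product: 10 (2S,3S)-7-chloro-3-(hydroxymethyl)-2-(3,4,5-trimethoxyphenyl)-2,3-dihydro-1,4-benzodioxin-5-ol
Conditions: Cu(acac)2 (5 mol %), N,N′-bis(4-hydroxy-2,6-dimethylphenyl)oxalamide (5 mol %), LiOH·H2O (3 equiv), DMSO/H2O 4:1, 80 °C; then dilute HCl
Reagents that add atoms: lithium hydroxide, [Li+].[OH-]
Why: Copper-catalysed Ullmann-type hydroxylation replaces the aryl bromide with OH, while the aryl chloride needs far higher temperature and excess aqueous hydroxide outcompetes the primary alcohol; the stereocentres are not involved.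

**Step 6**
Reactants: 10 (2S,3S)-7-chloro-3-(hydroxymethyl)-2-(3,4,5-trimethoxyphenyl)-2,3-dihydro-1,4-benzodioxin-5-ol; 11 (E)-2-(3,3-diethoxyprop-1-en-1-yl)-4,4,5,5-tetramethyl-1,3,2-dioxaborolane
Product: 13 (2E)-3-[(2S,3S)-8-hydroxy-2-(hydroxymethyl)-3-(3,4,5-trimethoxyphenyl)-2,3-dihydro-1,4-benzodioxin-6-yl]prop-2-enal, via diethyl acetal 12 (not isolated)
Conditions: Pd(OAc)2 (3 mol %), SPhos (2-dicyclohexylphosphino-2′,6′-dimethoxybiphenyl, 6 mol %), K3PO4 (3 equiv), 1,4-dioxane/H2O 5:1, 90 °C; then 1 M HCl, THF, rt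
Reagents that add atoms: water, O
Why: Suzuki–Miyaura coupling of the electron-rich aryl chloride with the alkenyl boronate (a dialkylbiarylphosphine ligand allows oxidative addition and tolerates free OH groups) keeps the E geometry, and mild acid hydrolysis of the acetal releases the enal of the target without touching the stereocentres.

**Compound list**
1 | 2,6-dibromo-4-chlorophenol | Oc1c(Br)cc(Cl)cc1Br | starting material
2 | propargyl bromide (3-bromoprop-1-yne) | C#CCBr | starting material
3 | 1,3-dibromo-5-chloro-2-(prop-2-yn-1-yloxy)benzene | C#CCOc1c(Br)cc(Cl)cc1Br | intermediate (not isolated)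
4 | 1,3-dibromo-5-chloro-2-(propa-1,2-dien-1-yloxy)benzene | C=C=COc1c(Br)cc(Cl)cc1Br | intermediate
5 | 3,4,5-trimethoxybenzaldehyde | COc1cc(C=O)cc(OC)c1OC | starting material
6 | (1S,2S)-2-(2,6-dibromo-4-chlorophenoxy)-1-(3,4,5-trimethoxyphenyl)but-3-en-1-ol | COc1cc([C@H](O)[C@@H](Oc2c(Br)cc(Cl)cc2Br)C=C)cc(OC)c1OC | intermediate
7 | (2S,3S)-5-bromo-7-chloro-3-ethenyl-2-(3,4,5-trimethoxyphenyl)-2,3-dihydro-1,4-benzodioxine | COc1cc([C@@H]2Oc3cc(Cl)cc(Br)c3O[C@H]2C=C)cc(OC)c1OC | intermediate
8 | (2R,3S)-8-bromo-6-chloro-3-(3,4,5-trimethoxyphenyl)-2,3-dihydro-1,4-benzodioxine-2-carbaldehyde (same spatial arrangement as 7; the descriptor changes only through priorities) | COc1cc([C@@H]2Oc3cc(Cl)cc(Br)c3O[C@H]2C=O)cc(OC)c1OC | intermediate (not isolated)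
9 | [(2S,3S)-8-bromo-6-chloro-3-(3,4,5-trimethoxyphenyl)-2,3-dihydro-1,4-benzodioxin-2-yl]methanol | COc1cc([C@@H]2Oc3cc(Cl)cc(Br)c3O[C@H]2CO)cc(OC)c1OC | intermediate
10 | (2S,3S)-7-chloro-3-(hydroxymethyl)-2-(3,4,5-trimethoxyphenyl)-2,3-dihydro-1,4-benzodioxin-5-ol | COc1cc([C@@H]2Oc3cc(Cl)cc(O)c3O[C@H]2CO)cc(OC)c1OC | intermediate
11 | (E)-2-(3,3-diethoxyprop-1-en-1-yl)-4,4,5,5-tetramethyl-1,3,2-dioxaborolane | CCOC(OCC)/C=C/B1OC(C)(C)C(C)(C)O1 | starting material
12 | (2S,3S)-7-[(1E)-3,3-diethoxyprop-1-en-1-yl]-3-(hydroxymethyl)-2-(3,4,5-trimethoxyphenyl)-2,3-dihydro-1,4-benzodioxin-5-ol | COc1cc([C@@H]2Oc3cc(/C=C/C(OCC)OCC)cc(O)c3O[C@H]2CO)cc(OC)c1OC | intermediate (not isolated)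
13 | (2E)-3-[(2S,3S)-8-hydroxy-2-(hydroxymethyl)-3-(3,4,5-trimethoxyphenyl)-2,3-dihydro-1,4-benzodioxin-6-yl]prop-2-enal | COc1cc([C@@H]2Oc3cc(/C=C/C=O)cc(O)c3O[C@H]2CO)cc(OC)c1OC | target

**Totals and risks**
Total step count: 6. Longest linear sequence: 6 (1 → 4 → 6 → 7 → 9 → 10 → 13).

Most likely to fail, first: step 2. The coupling is unproven for this bulky, electron-poor aryloxyallene; it could give the linear enol-ether regioisomer, low dr or ee, or lose the allene. The fallback sets out from 4 (with 5) and comes back at 6. Copper-hydride-catalysed hydroboration of 4 with pinacolborane (CuCl, 4,5-bis(diphenylphosphino)-9,9-dimethylxanthene, NaOtBu, THF, 0 °C) gives the (Z)-γ-aryloxyallyl pinacol boronate F1. Chiral-phosphoric-acid-catalysed allylboration of 5 (the TRIP enantiomer that gives the (1S,2S) series, 5 mol %, toluene, −30 °C) proceeds through a chair transition state to the O-boryl syn adduct F2, which aqueous work-up hydrolyses to 6.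

Second: step 5. Hydroxylation of a hindered, electron-rich aryl bromide may stall, or the primary alcohol may O-arylate. The fallback sets out from 9 and comes back at 10. Miyaura borylation (bis(pinacolato)diboron, PdCl2(dppf), KOAc, 1,4-dioxane, 85 °C; bromide reacts before chloride) gives the aryl pinacol boronate F3, and oxidation (H2O2, NaOH, THF/H2O, 0 °C) gives 10.

Third: step 6. The acetal-bearing alkenyl boronate may protodeboronate or couple sluggishly with the electron-rich chloride. The fallback sets out from 10 and comes back at 13. Suzuki vinylation with potassium vinyltrifluoroborate (Pd(OAc)2, SPhos, K2CO3, toluene/H2O, 90 °C) gives the styrene F4. Cross-metathesis of F4 with crotonaldehyde (second-generation Hoveyda–Grubbs catalyst, RuCl2(H2IMes)(=CH-C6H4-2-OiPr), 5 mol %, CH2Cl2, 40 °C) gives the (E)-enal 13.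

**Further compounds**
F1 | step 2 | (Z)-2-[3-(2,6-dibromo-4-chlorophenoxy)prop-2-en-1-yl]-4,4,5,5-tetramethyl-1,3,2-dioxaborolane | CC1(C)OB(C/C=C\Oc2c(Br)cc(Cl)cc2Br)OC1(C)C
F2 | step 2 | 2-{[(1S,2S)-2-(2,6-dibromo-4-chlorophenoxy)-1-(3,4,5-trimethoxyphenyl)but-3-en-1-yl]oxy}-4,4,5,5-tetramethyl-1,3,2-dioxaborolane | COc1cc([C@H](OB2OC(C)(C)C(C)(C)O2)[C@@H](Oc2c(Br)cc(Cl)cc2Br)C=C)cc(OC)c1OC
F3 | step 5 | [(2S,3S)-6-chloro-8-(4,4,5,5-tetramethyl-1,3,2-dioxaborolan-2-yl)-3-(3,4,5-trimethoxyphenyl)-2,3-dihydro-1,4-benzodioxin-2-yl]methanol | COc1cc([C@@H]2Oc3cc(Cl)cc(B4OC(C)(C)C(C)(C)O4)c3O[C@H]2CO)cc(OC)c1OC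
F4 | step 6 | (2S,3S)-7-ethenyl-3-(hydroxymethyl)-2-(3,4,5-trimethoxyphenyl)-2,3-dihydro-1,4-benzodioxin-5-ol | COc1cc([C@@H]2Oc3cc(C=C)cc(O)c3O[C@H]2CO)cc(OC)c1OC
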